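The six ring carbons are treated as a dearomatized phenol. The quaternary carbinol C1 and the allylic carbinol C4 of the cyclohexene ring are 1,4-related and flank the C5=C6 alkene, which is the pattern of a p-quinol whose two enone arms, C2=C3 and C6=C5, are enantiotopic. One amine-salt-catalysed epoxidation with H2O2 should choose one arm and lay an oxirane across C2–C3 on the face of the C1 hydroxyl, so that C1, C2 and C3 become stereogenic together. Its precursor is the achiral, silyl-protected 4-hydroxy-4-(oxymethyl)cyclohexa-2,5-dienone. Hydride delivery to C4 and benzoate attack at C3 with inversion then complete the array.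

Key step: step 3

Remark on numbering: ring atoms carry the target's numbers in every compound (C1 quaternary carbinol, C2 and C3 the oxirane carbons, C4 the carbon para to C1, C5=C6 the alkene); the CIP descriptors in the names refer to this numbering.

Remark on the catalyst: the amine, quinine- or quinidine-derived, is the one that gives the enantiomer drawn, and the absolute configuration is checked at compound 7 by MTPA ester analysis of the C4 carbinol before material is carried on.

Step 1
Reactants: 1 4-hydroxybenzyl alcohol
Product: 2 4-[(tert-butyldiphenylsilyloxy)methyl]phenol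
Conditions: TBDPSCl (1.05 equiv), imidazole, DMF, 0 °C
Reagents that add atoms: tert-butyl(chloro)diphenylsilane, CC(C)(C)[Si](Cl)(c1ccccc1)c1ccccc1
Why: Chemoselective silyl ether formation: with imidazole as the only base the phenol stays un-ionised, so the more nucleophilic primary benzylic hydroxyl should take up the bulky silyl chloride first when one equivalent is used at 0 °C; no stereocenter is involved.

Step 2
Reactants: 2 4-[(tert-butyldiphenylsilyloxy)methyl]phenol
Product: 4 p-quinol 4-hydroxy-4-[(tert-butyldiphenylsilyloxy)methyl]cyclohexa-2,5-dien-1-one, via hydroperoxy dienone 3 (not isolated)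
Conditions: KHSO5 (as 2KHSO5·KHSO4·K2SO4), NaHCO3, MeCN/H2O, rt; then Me2S, rt
Reagents that add atoms: potassium peroxymonosulfate (source of singlet oxygen), [K+].[O-]S(=O)(=O)OO
Why: Oxidative dearomatization by singlet oxygen followed by hydroperoxide reduction: bicarbonate-promoted decomposition of peroxymonosulfate releases singlet oxygen, which the electron-rich phenol should capture at its substituted para carbon to give 3, and Me2S then cleaves the O–O bond to the tertiary carbinol; 4 is achiral (mirror plane through C1 and C4) and the silyl ether blocks retro-aldol loss of formaldehyde.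

Step 3
Reactants: 4 p-quinol 4-hydroxy-4-[(tert-butyldiphenylsilyloxy)methyl]cyclohexa-2,5-dien-1-one; 5 hydrogen peroxide
Product: 6 syn-epoxy quinol (1S,2S,3R)-2,3-epoxy-1-hydroxy-1-[(tert-butyldiphenylsilyloxy)methyl]cyclohex-5-en-4-one (oxirane cis to the C1 hydroxyl)
Conditions: 9-amino-9-deoxy-epi-quinine·2CF3CO2H or 9-amino-9-deoxy-epi-quinidine·2CF3CO2H (10 mol%, pseudoenantiomer chosen for (1S,2S,3R)-6), 50% aq. H2O2 (1.3 equiv), 1,4-dioxane, 30 °C
Reagents that add atoms: none
Why: Proposed new method: the primary amine of the catalyst should condense with the unhindered C4 carbonyl of 4 (both α carbons are sp2 CH) to a chiral iminium ion, whose protonated quinuclidine hydrogen-bonds H2O2 and guides it to the β carbon C2 of one enone arm on the face of the C1 hydroxyl (C2–O bond), after which the enamine attacks the proximal peroxide oxygen through C3 with loss of water (C3–O bond) and hydrolysis frees the catalyst. The closest known reaction types are the primary-amine-salt (iminium) catalysed asymmetric Weitz–Scheffer epoxidation of simple cyclic enones with H2O2, the hydroxyl-syn nucleophilic epoxidation of 4-hydroxy-4-alkylcyclohexadienones and the organocatalytic desymmetrization of p-quinols by conjugate addition, which have not been merged into a desymmetrizing epoxidation of a prochiral dienone. The only ring closed is the oxirane, by a 3-exo-tet displacement at oxygen. The absolute configuration at C2 and C3, and with it at the formerly prochiral C1, is controlled by the catalyst through its choice between the enantiotopic arms C2=C3 and C6=C5, whereas the cis relation of the oxirane to the C1 hydroxyl is controlled by the substrate. The step therefore needs enantiotopic-group selectivity and syn facial selectivity together: the amine salt supplies the first, and the hydrogen-bonding C1 hydroxyl with the bulky CH2OTBDPS group screening the other face supplies the second. With H2O2 held near 1.3 equivalents the minor enantiomer, which still carries the catalyst-preferred alkene, should be drained to the meso bis-epoxide, so the enantiomeric purity of 6 should rise with conversion.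

Step 4
Reactants: 6 syn-epoxy quinol
Product: 7 all-cis epoxy diol (1S,2S,3S,4S)-2,3-epoxy-1-[(tert-butyldiphenylsilyloxy)methyl]cyclohex-5-ene-1,4-diol
Conditions: NaBH4, CeCl3·7H2O, MeOH, −78 °C
Reagents that add atoms: none
Why: Luche 1,2-reduction: the cerium-activated carbonyl should be attacked on the face opposite the adjacent oxirane oxygen (steric and lone-pair repulsion on the epoxide face, CH2OTBDPS pseudo-equatorial and out of the way), so the new C4 hydroxyl comes out cis to the epoxide (4S) while the C5=C6 alkene and the oxirane are left alone.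

Step 5
Reactants: 7 all-cis epoxy diol; 8 benzoic acid
Product: 9 (1S,2S,3R,4S)-3-benzoyloxy-1-[(tert-butyldiphenylsilyloxy)methyl]cyclohex-5-ene-1,2,4-triol
Conditions: PhCO2H (4 equiv), Bu4N+ PhCO2− (20 mol%), toluene, 70 °C
Reagents that add atoms: none
Why: Carboxylate SN2 opening of an epoxide: benzoate should attack C3 from the α face with inversion (3R), because the backside of C2 is screened by the quaternary C1 and its α-CH2OTBDPS group, while C2 keeps the epoxide oxygen as its β hydroxyl; both flanking hydroxyls are cis to the oxirane and so cannot open or shift it, and the benzoic acid buffer suppresses benzoyl migration.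

Step 6
Reactants: 9 (1S,2S,3R,4S)-3-benzoyloxy-1-[(tert-butyldiphenylsilyloxy)methyl]cyclohex-5-ene-1,2,4-triol
Product: 10 (1S,2S,3R,4S)-3-benzoyloxy-1-(hydroxymethyl)cyclohex-5-ene-1,2,4-triol
Conditions: HF·pyridine, THF/pyridine, 0 °C to rt
Reagents that add atoms: none
Why: Fluoride-mediated desilylation: the strong Si–F bond drives cleavage of the primary silyl ether, and the weakly acidic, pyridine-buffered medium forms no alkoxide, so the C3 benzoate should stay in place and no stereocenter is touched.

Step 7
Reactants: 10 (1S,2S,3R,4S)-3-benzoyloxy-1-(hydroxymethyl)cyclohex-5-ene-1,2,4-triol; 11 benzoyl chloride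
Product: 12 target, [(1S,2S,3R,4S)-3-benzoyloxy-1,2,4-trihydroxycyclohex-5-en-1-yl]methyl benzoate
Conditions: BzCl (1.05 equiv), 2,4,6-collidine, CH2Cl2/THF, −78 to −40 °C
Reagents that add atoms: none
Why: Selective O-acylation with an acid chloride and a hindered pyridine base: at low temperature and with one equivalent of reagent the only primary hydroxyl should react well ahead of the secondary C2 and C4 hydroxyls and the tertiary C1 hydroxyl, giving the target with all stereocenters untouched.

Compound list
1 | 4-hydroxybenzyl alcohol | OCc1ccc(O)cc1 | starting material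
2 | 4-[(tert-butyldiphenylsilyloxy)methyl]phenol | CC(C)(C)[Si](OCc1ccc(O)cc1)(c1ccccc1)c1ccccc1 | intermediate
3 | 4-hydroperoxy-4-[(tert-butyldiphenylsilyloxy)methyl]cyclohexa-2,5-dien-1-one (not isolated) | CC(C)(C)[Si](OCC1(OO)C=CC(=O)C=C1)(c1ccccc1)c1ccccc1 | intermediate
4 | 4-hydroxy-4-[(tert-butyldiphenylsilyloxy)methyl]cyclohexa-2,5-dien-1-one (achiral p-quinol) | CC(C)(C)[Si](OCC1(O)C=CC(=O)C=C1)(c1ccccc1)c1ccccc1 | intermediate
5 | hydrogen peroxide | OO | starting material
6 | (1S,2S,3R)-2,3-epoxy-1-hydroxy-1-[(tert-butyldiphenylsilyloxy)methyl]cyclohex-5-en-4-one, oxirane cis to the hydroxyl [systematic: (4S,5S,6R)-5,6-epoxy-4-hydroxy-4-(silyloxymethyl)cyclohex-2-en-1-one] | CC(C)(C)[Si](OC[C@@]1(O)C=CC(=O)[C@@H]2O[C@H]12)(c1ccccc1)c1ccccc1 | intermediate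
7 | (1S,2S,3S,4S)-2,3-epoxy-1-[(tert-butyldiphenylsilyloxy)methyl]cyclohex-5-ene-1,4-diol, both hydroxyls and the oxirane on the β face | CC(C)(C)[Si](OC[C@@]1(O)C=C[C@H](O)[C@@H]2O[C@H]12)(c1ccccc1)c1ccccc1 | intermediate
8 | benzoic acid | O=C(O)c1ccccc1 | starting material
9 | (1S,2S,3R,4S)-3-benzoyloxy-1-[(tert-butyldiphenylsilyloxy)methyl]cyclohex-5-ene-1,2,4-triol (1β,2β,4β-hydroxyls, 3α-benzoate) | CC(C)(C)[Si](OC[C@@]1(O)C=C[C@H](O)[C@@H](OC(=O)c2ccccc2)[C@@H]1O)(c1ccccc1)c1ccccc1 | intermediate
10 | (1S,2S,3R,4S)-3-benzoyloxy-1-(hydroxymethyl)cyclohex-5-ene-1,2,4-triol | OC[C@@]1(O)C=C[C@H](O)[C@@H](OC(=O)c2ccccc2)[C@@H]1O | intermediate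
11 | benzoyl chloride | O=C(Cl)c1ccccc1 | starting material
12 | [(1S,2S,3R,4S)-3-benzoyloxy-1,2,4-trihydroxycyclohex-5-en-1-yl]methyl benzoate (1α-benzoyloxymethyl-3α-benzoyloxycyclohex-5-en-1β,2β,4β-triol) | O=C(OC[C@@]1(O)C=C[C@H](O)[C@@H](OC(=O)c2ccccc2)[C@@H]1O)c1ccccc1 | target

Total step count: 7
Longest linear sequence: 7 steps (1 to 12)

Steps most likely to fail

1. Step 3 (the proposed method). The amine salt may form the iminium ion of the cross-conjugated dienone too slowly, may discriminate poorly between the two enone arms, or may allow over-epoxidation to consume the product. The fallback sets out from 4 and uses known chemistry. Uncatalysed Weitz–Scheffer epoxidation (30% H2O2, LiOH, MeOH, 0 °C), known to go syn to the hydroxyl in 4-hydroxy-4-alkyl dienones, should give the racemic syn-epoxy quinol F1. Luche reduction as in step 4 should give the racemic all-cis epoxy diol F2. Lipase-catalysed acetylation of the C4 carbinol (Candida antarctica lipase B, vinyl acetate, MTBE, rt), run beyond half conversion, should remove the faster-reacting antipode as the mirror-image-series C4 acetate F3. By the empirical size rule for lipases, the (4R) carbinol is the one expected to be acylated, because its bulkier epoxide flank outranks the vinyl flank. The unreacted (4S) alcohol is compound 7, where the route is rejoined; the assignment would be confirmed by MTPA esters. Half of the material is lost.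

2. Step 5. Opening at the hindered oxirane may be slow. Attack may divide between C3 and C2, since the steric preference for C3 is opposed by the preference for diaxial opening. The benzoyl group may also migrate from O3 to O4 or O2 on heating. The fallback sets out from 7. Silylation of the secondary allylic C4 hydroxyl (TBSCl, imidazole, DMF; the tertiary hydroxyl is inert) gives the 4-O-TBS ether of the epoxy diol F4. Ti(OiPr)4-mediated opening with benzoic acid (CH2Cl2, rt) follows: the C1 hydroxyl, the only one left and cis to the oxirane, binds titanium together with the epoxide oxygen, and benzoate is delivered to the distal carbon C3 of the C1(OH)–C2–C3 epoxy alcohol unit. This gives the 3-O-benzoyl 4-O-TBS diol F5, whose benzoate can no longer move to O4. HF·pyridine then cleaves both silyl ethers and the route is rejoined at compound 10.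

3. Step 4. Facial selectivity of hydride delivery may be poor if the tertiary hydroxyl or chelation steers borohydride to the oxirane face. The fallback sets out from 6. Whatever C4 α-epimer of the epoxy diol F6 forms is separated and inverted by Mitsunobu esterification (4-nitrobenzoic acid, PPh3, DIAD, THF, 0 °C) to the β-configured C4 4-nitrobenzoate F7. Methanolysis (K2CO3, MeOH, 0 °C) returns compound 7; the cis-epoxy alcohol cannot undergo Payne rearrangement under these conditions.

Further compounds
F1 | step 3 | racemic syn-epoxy quinol (racemate of 6, both enantiomers written) | CC(C)(C)[Si](OC[C@@]1(O)C=CC(=O)[C@@H]2O[C@H]12)(c1ccccc1)c1ccccc1.CC(C)(C)[Si](OC[C@]1(O)C=CC(=O)[C@H]2O[C@@H]12)(c1ccccc1)c1ccccc1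
F2 | step 3 | racemic all-cis epoxy diol (racemate of 7, both enantiomers written) | CC(C)(C)[Si](OC[C@@]1(O)C=C[C@H](O)[C@@H]2O[C@H]12)(c1ccccc1)c1ccccc1.CC(C)(C)[Si](OC[C@]1(O)C=C[C@@H](O)[C@H]2O[C@@H]12)(c1ccccc1)c1ccccc1
F3 | step 3 | C4 acetate of the enantiomer of 7, (1R,2R,3R,4R)-4-acetoxy-2,3-epoxy-1-[(tert-butyldiphenylsilyloxy)methyl]cyclohex-5-en-1-ol | CC(C)(C)[Si](OC[C@]1(O)C=C[C@@H](OC(C)=O)[C@H]2O[C@@H]12)(c1ccccc1)c1ccccc1
F4 | step 5 | 4-O-tert-butyldimethylsilyl ether of 7 | CC(C)(C)[Si](OC[C@@]1(O)C=C[C@H](O[Si](C)(C)C(C)(C)C)[C@@H]2O[C@H]12)(c1ccccc1)c1ccccc1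
F5 | step 5 | 4-O-tert-butyldimethylsilyl ether of 9 (3α-benzoate, 1β,2β-diol, both silyl ethers intact) | CC(C)(C)[Si](OC[C@@]1(O)C=C[C@H](O[Si](C)(C)C(C)(C)C)[C@@H](OC(=O)c2ccccc2)[C@@H]1O)(c1ccccc1)c1ccccc1
F6 | step 4 | C4 epimer of 7 (4α-hydroxyl, trans to the oxirane) | CC(C)(C)[Si](OC[C@@]1(O)C=C[C@@H](O)[C@@H]2O[C@H]12)(c1ccccc1)c1ccccc1
F7 | step 4 | 4-O-(4-nitrobenzoyl) ester of 7 (4β-ester) | CC(C)(C)[Si](OC[C@@]1(O)C=C[C@H](OC(=O)c3ccc(cc3)[N+](=O)[O-])[C@@H]2O[C@H]12)(c1ccccc1)c1ccccc1
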